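**Plan**

- Retrosynthetic cuts, in order: the two ester C–O bonds; the C13–O and C14–O bonds (back to an E-C13=C14 allylic alcohol); the second C4–CH3 bond and the C3 oxygen (back to a ring A enone); C9–C10 (ring B); then C8–C9 and C5–C6.
- Forward: ring A is bought as an arene. The chain is joined at C5–C6 (Negishi coupling) and at C8–C9 (nickel-catalysed alkyne–aldehyde coupling with a geraniol-derived C7 aldehyde). Ring B then closes by palladium-catalysed allylic dearomatisation. After that ring A is reduced, methylated and deoxygenated, and the side chain is oxidised and acylated.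
- Enabling feature (labdane numbering): ring A (C1–C5 and C10) with its C10 methyl (C20) and one C4 methyl is a masked 2,4-dimethylphenol whose para carbon is C10. The exocyclic C8=C17 methylene next to C9 is what remains of a 2-substituted allyl electrophile. Ring B (C5–C10) can therefore close by attack of C10 on C9.
- Stereochemistry: C9 and C10 come from the chiral palladium catalyst acting on a racemic carbonate. C5 comes from axial protonation in the Li/NH3 reduction. C13 and C14 come from Sharpless epoxidation with D-(−)-diethyl tartrate followed by hydrolysis with inversion at C13.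
- A trimethylsilyl group on C17 is carried through the ring closure to steer the nucleophile to C9 rather than to the unsubstituted allyl terminus. It is removed afterwards by way of the vinyl iodide.

Key step: step 10

Remark: the sense of induction of (R)-BINAP in step 10 cannot be predicted with certainty; it is taken to be the one drawn, and (S)-BINAP would be used if it proves opposite.
Remark: the C8=C17 double bond is drawn E in 17, 19 and 20 (silicon or iodine trans to C9); any Z isomer arising from the allyl face exchange in step 10 is carried along, and both converge at 22.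
Remark: 3-bromo-2,4-dimethylaniline is taken to be a catalogue compound.

**Route**

Step 1
Reactants: 1 3-bromo-2,4-dimethylaniline
Product: 3 3-bromo-2,4-dimethylphenol, via diazonium hydrogensulfate 2 (not isolated)
Conditions: NaNO2, aq. H2SO4, 0 °C; then aq. H2SO4, 100 °C
Reagents that add atoms: water, O
Why: Diazotisation of the aniline and thermal hydrolysis of the arenediazonium salt exchange NH2 for OH and leave the hindered C–Br bond intact.

Step 2
Reactants: 3 3-bromo-2,4-dimethylphenol
Product: 4 (3-bromo-2,4-dimethylphenoxy)(tert-butyl)dimethylsilane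
Conditions: t-BuMe2SiCl, imidazole, DMF, 23 °C
Reagents that add atoms: tert-butyldimethylsilyl chloride, CC(C)(C)[Si](C)(C)Cl
Why: Routine silylation masks the phenol for the organometallic steps, and an aryl silyl ether can later be cleaved selectively beside an alkyl silyl ether.

Step 3
Reactants: 4 (3-bromo-2,4-dimethylphenoxy)(tert-butyl)dimethylsilane; 5 (4-bromobut-1-yn-1-yl)trimethylsilane
Product: 7 tert-butyl{2,4-dimethyl-3-[4-(trimethylsilyl)but-3-yn-1-yl]phenoxy}dimethylsilane, via alkylzinc bromide 6 (not isolated)
Conditions: 5, Zn, LiCl, THF, 50 °C; then 4, Pd(OAc)2 (2 mol %), SPhos (4 mol %), THF, 65 °C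
Reagents that add atoms: none
Why: Negishi coupling of the primary alkylzinc reagent (made by zinc insertion) with the di-ortho-substituted aryl bromide forms C5–C6, and the bulky biarylphosphine is the ligand type that tolerates this hindrance.

Step 4
Reactants: 8 geraniol
Product: 9 geranyl triisopropylsilyl ether
Conditions: i-Pr3SiCl, imidazole, DMF, 23 °C
Reagents that add atoms: triisopropylsilyl chloride, CC(C)[Si](Cl)(C(C)C)C(C)C
Why: Silylation of the primary allylic alcohol gives an ether that, unlike an allylic ester, is not ionised by zerovalent palladium and tolerates hydride and dissolving lithium.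

Step 5
Reactants: 9 geranyl triisopropylsilyl ether
Product: 10 racemic 6,7-epoxygeranyl triisopropylsilyl ether
Conditions: mCPBA, NaHCO3, CH2Cl2, −20 → 0 °C
Reagents that add atoms: 3-chloroperoxybenzoic acid, OOC(=O)c1cccc(Cl)c1
Why: Prilezhaev epoxidation should prefer the remote trisubstituted alkene, because the other one is deactivated by the allylic oxygen, and the new stereocentre is destroyed in step 6.

Step 6
Reactants: 10 racemic 6,7-epoxygeranyl triisopropylsilyl ether
Product: 12 (E)-4-methyl-6-(triisopropylsilyloxy)hex-4-enal, via glycol 11 (not isolated)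
Conditions: H5IO6, THF/H2O, 0 °C
Reagents that add atoms: none
Why: Periodic acid opens the epoxide with water at the tertiary carbon and cleaves the resulting glycol (Malaprade reaction) to the C7 aldehyde and acetone.

Step 7
Reactants: 7 tert-butyl{2,4-dimethyl-3-[4-(trimethylsilyl)but-3-yn-1-yl]phenoxy}dimethylsilane; 12 (E)-4-methyl-6-(triisopropylsilyloxy)hex-4-enal
Product: 14 rac-(1E,6E)-2-{2-[3-(tert-butyldimethylsilyloxy)-2,6-dimethylphenyl]ethyl}-6-methyl-8-(triisopropylsilyloxy)-1-(trimethylsilyl)octa-1,6-dien-3-ol, via diethylborinate 13 (not isolated)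
Conditions: Ni(cod)2 (10 mol %), PBu3 (20 mol %), BEt3, toluene, 23 °C; aq. NH4Cl
Reagents that add atoms: none
Why: Nickel-catalysed reductive coupling of an alkyne with an aldehyde forms C8–C9 at the alkyne carbon remote from silicon (oxidative cyclisation), and ethyl transfer from boron, β-hydride elimination and C–H reductive elimination deliver hydrogen to C17 syn to C9, giving the E-vinylsilane; C9 is formed racemic, which step 10 tolerates.

Step 8
Reactants: 14 the racemic allylic alcohol
Product: 15 methyl carbonate of alcohol 14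
Conditions: ClCO2Me, pyridine, DMAP (cat.), CH2Cl2, 0 °C
Reagents that add atoms: methyl chloroformate, COC(=O)Cl
Why: DMAP-catalysed acylation of the secondary allylic alcohol installs a leaving group that ionises readily and releases its own base (methoxide) on ionisation.

Step 9
Reactants: 15 methyl carbonate of alcohol 14
Product: 16 methyl rac-(1E,6E)-2-[2-(3-hydroxy-2,6-dimethylphenyl)ethyl]-6-methyl-8-(triisopropylsilyloxy)-1-(trimethylsilyl)octa-1,6-dien-3-yl carbonate
Conditions: KHF2, MeOH, 23 °C
Reagents that add atoms: none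
Why: KHF2 in methanol cleaves aryl silyl ethers selectively, since phenoxide is the better leaving group on silicon, and should leave the alkyl triisopropylsilyl ether, the vinylsilane and the carbonate untouched.

Step 10
Reactants: 16 the racemic phenol carbonate
Product: 17 (8(17)E,13E)-17-(trimethylsilyl)-15-(triisopropylsilyloxy)-19-norlabda-1,4,8(17),13-tetraen-3-one (9α-H; 10β-CH3)
Conditions: Pd2(dba)3 (2.5 mol %), (R)-BINAP (6 mol %), THF (0.01 M), 50 °C
Reagents that add atoms: none
Why: Proposed new method: zerovalent palladium ionises the racemic carbonate with loss of CO2 and methoxide, the methoxide deprotonates the phenol, and the phenoxide para carbon C10 attacks the allyl terminus C9 on the face away from palladium, forming C9–C10 and dearomatising ring A; the closest known reaction type is the intramolecular palladium-catalysed allylic dearomatisation of para-tethered phenols to spirocyclohexadienones, from which this case differs by the fused ring and by the tether on the central allyl carbon. Ring B (C5–C6–C7–C8–C9–C10) closes as a six-membered ring in an endo sense, since C8 and C9 of the allyl unit both end up in the ring and C8=C17 stays exocyclic. C9 is set by anti attack on the allyl face selected by the (R)-BINAP–palladium fragment after the diastereomeric allyl complexes have interconverted by π–σ–π slippage through C17, so both enantiomers of 16 should converge; C10 is set by the same chiral pocket together with a chair-like closure in which the C11 chain on C9 lies pseudo-equatorial and hence cis to the C20 methyl. The step needs attack at C9 and not at C17, which would close an isomeric six-membered ring; the trimethylsilyl group on C17 is there to secure this, because nucleophiles add to silyl-substituted allylpalladium units at the terminus remote from silicon. It also needs para attack at C10 over ortho attack at C4 and over O-alkylation: C4 is wedged between the oxygen-bearing C3 and the tether carbon C5 and would give the less stable linearly conjugated dienone, an intramolecular ether would be a strained meta-bridged ring, and intermolecular O-allylation is reversible under palladium and suppressed by dilution.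

Step 11
Reactants: 17 the ring A dienone
Product: 19 (8(17)E,13E)-17-(trimethylsilyl)-15-(triisopropylsilyloxy)-19-norlabda-4,8(17),13-trien-3-one, via lithium dienolate 18 (not isolated)
Conditions: LiBH(s-Bu)3, THF, −78 °C; aq. NH4Cl
Reagents that add atoms: none
Why: The bulky borohydride adds hydride in conjugate fashion to the β-unsubstituted C1=C2 arm of the cross-conjugated dienone (the tetrasubstituted C4=C5 arm is too hindered), and protonation of the dienolate at C2 on work-up gives the C4=C5 enone.

Step 12
Reactants: 19 the silylated enone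
Product: 20 (8(17)E,13E)-17-iodo-15-(triisopropylsilyloxy)-19-norlabda-4,8(17),13-trien-3-one
Conditions: N-iodosuccinimide, (CF3)2CHOH, 0 °C
Reagents that add atoms: N-iodosuccinimide, O=C1CCC(=O)N1I
Why: Ipso-iododesilylation of the vinylsilane (electrophilic attack at the silicon-bearing C17, then loss of silicon from the β-silyl cation) removes the control element without protic acid, so the exocyclic double bond has no pathway to migrate into the ring.

Step 13
Reactants: 20 the vinyl iodide enone
Product: 22 (13E)-15-(triisopropylsilyloxy)labda-8(17),13-dien-3-one, via lithium enolate 21 (not isolated)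
Conditions: Li (4.4 equiv), NH3/THF, t-BuOH (2 equiv), −78 °C; isoprene; then MeI, −78 → −33 °C
Reagents that add atoms: iodomethane, CI
Why: Dissolving lithium hydrogenolyses the vinyl C–I bond to the C17 methylene and reduces the enone (Birch-type reductive alkylation) with axial protonation at C5 anti to the C20 methyl, which sets the trans ring fusion, and the regiodefined C3–C4 enolate is then methylated at C4 to complete the gem-dimethyl group.

Step 14
Reactants: 22 the 4,4-dimethyl-3-ketone
Product: 23 (E)-tosylhydrazone of ketone 22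
Conditions: TsNHNH2, PPTS (cat.), EtOH, 70 °C
Reagents that add atoms: 4-methylbenzenesulfonohydrazide, Cc1ccc(cc1)S(=O)(=O)NN
Why: Condensation of the ketone with the sulfonyl hydrazide gives the hydrazone, with the sulfonamide nitrogen turned away from the gem-dimethyl carbon.

Step 15
Reactants: 23 the tosylhydrazone
Product: 26 (13E)-15-(triisopropylsilyloxy)labda-8(17),13-diene, via hydrazinylborane 24 (not isolated), via alkyldiazene 25 (not isolated)
Conditions: catecholborane, CHCl3, 0 °C; then NaOAc·3H2O, 60 °C
Reagents that add atoms: none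
Why: In this Caglioti-type hydrazone reduction catecholborane hydroborates the C=N bond, acetate then expels sulfinate to give an alkyldiazene, and loss of N2 leaves the C3 methylene under conditions mild enough for the silyl ether and both alkenes.

Step 16
Reactants: 26 the silyl ether
Product: 27 (13E)-labda-8(17),13-dien-15-ol
Conditions: Bu4NF, THF, 23 °C
Reagents that add atoms: none
Why: Fluoride cleaves the Si–O bond and frees the allylic alcohol that must direct the epoxidation.

Step 17
Reactants: 27 (13E)-labda-8(17),13-dien-15-ol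
Product: 28 (13R,14R)-13,14-epoxylabd-8(17)-en-15-ol
Conditions: Ti(Oi-Pr)4 (10 mol %), D-(−)-diethyl tartrate (12 mol %), t-BuOOH, 4 Å sieves, CH2Cl2, −20 °C
Reagents that add atoms: tert-butyl hydroperoxide, CC(C)(C)OO
Why: In the Sharpless asymmetric epoxidation the titanium–D-tartrate complex delivers oxygen to the face of the E-allylic alcohol that gives the (13R,14R)-epoxide under reagent control, and the C8=C17 alkene, which has no directing hydroxyl, is not touched.

Step 18
Reactants: 28 (13R,14R)-13,14-epoxylabd-8(17)-en-15-ol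
Product: 29 (13S,14R)-labd-8(17)-ene-13,14,15-triol
Conditions: HClO4 (cat.), THF/H2O, 0 °C
Reagents that add atoms: water, O
Why: In this acid-catalysed epoxide hydrolysis water attacks the tertiary C13 from the back side (C14 is deactivated by the neighbouring CH2OH), so C13 is inverted to S while C14 keeps its R configuration.

Step 19
Reactants: 29 (13S,14R)-labd-8(17)-ene-13,14,15-triol
Product: 30 (13S,14R)-13,14-dihydroxylabd-8(17)-en-15-yl acetate
Conditions: AcCl, 2,4,6-collidine, CH2Cl2, −78 °C
Reagents that add atoms: acetyl chloride, CC(=O)Cl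
Why: Acetyl chloride with a hindered pyridine base at low temperature acylates the primary hydroxyl selectively over the secondary and tertiary ones on steric grounds.

Step 20
Reactants: 30 (13S,14R)-13,14-dihydroxylabd-8(17)-en-15-yl acetate
Product: 31 (13S,14R)-15-acetoxy-13-hydroxylabd-8(17)-en-14-yl propanoate
Conditions: (EtCO)2O, Et3N, DMAP (cat.), CH2Cl2, 0 °C
Reagents that add atoms: propanoic anhydride, CCC(=O)OC(=O)CC
Why: DMAP-catalysed acylation esterifies the remaining secondary hydroxyl, while the tertiary C13 hydroxyl is too hindered to react at 0 °C.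

**Compound list**

1 | 3-bromo-2,4-dimethylaniline | Cc1ccc(N)c(C)c1Br | starting material
2 | 3-bromo-2,4-dimethylbenzenediazonium hydrogensulfate | Cc1ccc([N+]#N)c(C)c1Br.OS(=O)(=O)[O-] | intermediate
3 | 3-bromo-2,4-dimethylphenol | Cc1ccc(O)c(C)c1Br | intermediate
4 | (3-bromo-2,4-dimethylphenoxy)(tert-butyl)dimethylsilane | Cc1ccc(O[Si](C)(C)C(C)(C)C)c(C)c1Br | intermediate
5 | (4-bromobut-1-yn-1-yl)trimethylsilane | C[Si](C)(C)C#CCCBr | starting material
6 | [4-(trimethylsilyl)but-3-yn-1-yl]zinc bromide | C[Si](C)(C)C#CCC[Zn]Br | intermediate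
7 | tert-butyl{2,4-dimethyl-3-[4-(trimethylsilyl)but-3-yn-1-yl]phenoxy}dimethylsilane | Cc1ccc(O[Si](C)(C)C(C)(C)C)c(C)c1CCC#C[Si](C)(C)C | intermediate
8 | geraniol | CC(C)=CCC/C(C)=C/CO | starting material
9 | geranyl triisopropylsilyl ether | CC(C)=CCC/C(C)=C/CO[Si](C(C)C)(C(C)C)C(C)C | intermediate
10 | racemic 6,7-epoxygeranyl triisopropylsilyl ether | CC1(C)OC1CC/C(C)=C/CO[Si](C(C)C)(C(C)C)C(C)C | intermediate
11 | racemic (E)-2,6-dimethyl-8-(triisopropylsilyloxy)oct-6-ene-2,3-diol | CC(C)(O)C(O)CC/C(C)=C/CO[Si](C(C)C)(C(C)C)C(C)C | intermediate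
12 | (E)-4-methyl-6-(triisopropylsilyloxy)hex-4-enal | O=CCC/C(C)=C/CO[Si](C(C)C)(C(C)C)C(C)C | intermediate
13 | diethylborinate of alcohol 14 | Cc1ccc(O[Si](C)(C)C(C)(C)C)c(C)c1CC/C(=C\[Si](C)(C)C)C(OB(CC)CC)CC/C(C)=C/CO[Si](C(C)C)(C(C)C)C(C)C | intermediate
14 | rac-(1E,6E)-2-{2-[3-(tert-butyldimethylsilyloxy)-2,6-dimethylphenyl]ethyl}-6-methyl-8-(triisopropylsilyloxy)-1-(trimethylsilyl)octa-1,6-dien-3-ol (carbinol carbon = C9) | Cc1ccc(O[Si](C)(C)C(C)(C)C)c(C)c1CC/C(=C\[Si](C)(C)C)C(O)CC/C(C)=C/CO[Si](C(C)C)(C(C)C)C(C)C | intermediate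
15 | methyl carbonate of alcohol 14 | Cc1ccc(O[Si](C)(C)C(C)(C)C)c(C)c1CC/C(=C\[Si](C)(C)C)C(OC(=O)OC)CC/C(C)=C/CO[Si](C(C)C)(C(C)C)C(C)C | intermediate
16 | methyl rac-(1E,6E)-2-[2-(3-hydroxy-2,6-dimethylphenyl)ethyl]-6-methyl-8-(triisopropylsilyloxy)-1-(trimethylsilyl)octa-1,6-dien-3-yl carbonate | Cc1ccc(O)c(C)c1CC/C(=C\[Si](C)(C)C)C(OC(=O)OC)CC/C(C)=C/CO[Si](C(C)C)(C(C)C)C(C)C | intermediate
17 | (8(17)E,13E)-17-(trimethylsilyl)-15-(triisopropylsilyloxy)-19-norlabda-1,4,8(17),13-tetraen-3-one (9α-H, 10β-CH3) | C[Si](C)(C)/C=C1\CCC2=C(C)C(=O)C=C[C@]2(C)[C@H]1CC/C(C)=C/CO[Si](C(C)C)(C(C)C)C(C)C | intermediate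
18 | lithium 2,4-dienolate formed from 17 by hydride addition at C1 | C[Si](C)(C)/C=C1\CCC2=C(C)C(O[Li])=CC[C@]2(C)[C@H]1CC/C(C)=C/CO[Si](C(C)C)(C(C)C)C(C)C | intermediate
19 | (8(17)E,13E)-17-(trimethylsilyl)-15-(triisopropylsilyloxy)-19-norlabda-4,8(17),13-trien-3-one | C[Si](C)(C)/C=C1\CCC2=C(C)C(=O)CC[C@]2(C)[C@H]1CC/C(C)=C/CO[Si](C(C)C)(C(C)C)C(C)C | intermediate
20 | (8(17)E,13E)-17-iodo-15-(triisopropylsilyloxy)-19-norlabda-4,8(17),13-trien-3-one | I/C=C1\CCC2=C(C)C(=O)CC[C@]2(C)[C@H]1CC/C(C)=C/CO[Si](C(C)C)(C(C)C)C(C)C | intermediate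
21 | lithium C3–C4 enolate of the 5α-H ketone (C17 methylene) | C=C1CC[C@H]2C(C)=C(O[Li])CC[C@]2(C)[C@H]1CC/C(C)=C/CO[Si](C(C)C)(C(C)C)C(C)C | intermediate
22 | (13E)-15-(triisopropylsilyloxy)labda-8(17),13-dien-3-one | C=C1CC[C@H]2C(C)(C)C(=O)CC[C@]2(C)[C@H]1CC/C(C)=C/CO[Si](C(C)C)(C(C)C)C(C)C | intermediate
23 | (E)-tosylhydrazone of ketone 22 | C=C1CC[C@H]2C(C)(C)/C(=N/NS(=O)(=O)c3ccc(C)cc3)CC[C@]2(C)[C@H]1CC/C(C)=C/CO[Si](C(C)C)(C(C)C)C(C)C | intermediate
24 | N-(1,3,2-benzodioxaborol-2-yl)-N'-tosylhydrazine at C3 (C3 configuration immaterial) | C=C1CC[C@H]2C(C)(C)C(N(NS(=O)(=O)c3ccc(C)cc3)B4Oc5ccccc5O4)CC[C@]2(C)[C@H]1CC/C(C)=C/CO[Si](C(C)C)(C(C)C)C(C)C | intermediate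
25 | C3 alkyldiazene (C3 configuration immaterial) | C=C1CC[C@H]2C(C)(C)C(N=N)CC[C@]2(C)[C@H]1CC/C(C)=C/CO[Si](C(C)C)(C(C)C)C(C)C | intermediate
26 | (13E)-15-(triisopropylsilyloxy)labda-8(17),13-diene | C=C1CC[C@H]2C(C)(C)CCC[C@]2(C)[C@H]1CC/C(C)=C/CO[Si](C(C)C)(C(C)C)C(C)C | intermediate
27 | (13E)-labda-8(17),13-dien-15-ol | C=C1CC[C@H]2C(C)(C)CCC[C@]2(C)[C@H]1CC/C(C)=C/CO | intermediate
28 | (13R,14R)-13,14-epoxylabd-8(17)-en-15-ol | C=C1CC[C@H]2C(C)(C)CCC[C@]2(C)[C@H]1CC[C@@]3(C)O[C@@H]3CO | intermediate
29 | (13S,14R)-labd-8(17)-ene-13,14,15-triol | C=C1CC[C@H]2C(C)(C)CCC[C@]2(C)[C@H]1CC[C@](C)(O)[C@@H](CO)O | intermediate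
30 | (13S,14R)-13,14-dihydroxylabd-8(17)-en-15-yl acetate | C=C1CC[C@H]2C(C)(C)CCC[C@]2(C)[C@H]1CC[C@](C)(O)[C@@H](COC(C)=O)O | intermediate
31 | (13S,14R)-15-acetoxy-13-hydroxylabd-8(17)-en-14-yl propanoate | C=C1CC[C@H]2C(C)(C)CCC[C@]2(C)[C@H]1CC[C@](C)(O)[C@@H](COC(C)=O)OC(=O)CC | target

**Count and risks**

Total step count: 20. Longest linear sequence: 17 steps (steps 1–3 or 4–6, then 7–20).

Step 10 (ring closure). What may go wrong: the phenoxide may react through C4 or through oxygen, the wrong allyl face may be attacked, or ionisation of the trisubstituted vinylsilane carbonate may be slow. The fallback is stereospecific instead of catalyst-controlled and uses known reaction types. It sets out from alcohol 14. Dess–Martin oxidation gives the C9 ketone F1. Corey–Bakshi–Shibata reduction ((R)-2-methyl-CBS-oxazaborolidine, BH3·SMe2) should give the (9S)-alcohol F2. Appel-type chlorination (PPh3, hexachloroacetone) converts it with inversion into the (9R)-allylic chloride F3. KHF2 in MeOH frees the phenol to give the chlorophenol F4. KOt-Bu in t-BuOH/THF then closes ring B by intramolecular para C-alkylation of the phenoxide (alkylative dearomatisation, an SN2 displacement with inversion at C9). The C17 silyl group blocks the SN2' path, and C10 is set by the pseudo-equatorial C11 chain. The fallback returns to the route at dienone 17.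

Step 13 (reductive removal of iodine and reductive methylation in one flask). What may go wrong: the enolate may be protonated or equilibrated by the extra base formed during C–I cleavage, giving non-methylated or over-methylated ketone, and excess metal may cleave the allylic C–O bond. The fallback separates the tasks and alkylates an isolable, regiodefined enol silane. It sets out from vinyl iodide 20. A radical chain reduction (Bu3SnH, AIBN, benzene, 80 °C) gives the iodine-free enone F5. Li (2.2 equiv) in NH3/THF with t-BuOH (1 equiv), then Me3SiCl/Et3N, gives the trimethylsilyl enol ether F6. MeLi in THF regenerates lithium enolate 21 free of ammonia and alkoxide, and MeI then gives ketone 22.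

Step 18 (epoxide hydrolysis). What may go wrong: ionisation at C13 instead of back-side attack would erode the C13 configuration, and the C13 cation could be captured by the C8=C17 alkene. The fallback runs under basic conditions and inverts C14 instead of C13. It sets out from allylic alcohol 27. Sharpless epoxidation with L-(+)-diethyl tartrate gives the (13S,14S)-epoxy alcohol F7. Aqueous NaOH in t-BuOH at 70 °C induces Payne rearrangement to the (13S,14R)-14,15-epoxy-13-ol F8, which is not isolated. Hydroxide opens it at the primary C15 and gives the same triol 29 without any cationic intermediate.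

**Further compounds**

F1 | step 10 | (1E,6E)-2-{2-[3-(tert-butyldimethylsilyloxy)-2,6-dimethylphenyl]ethyl}-6-methyl-8-(triisopropylsilyloxy)-1-(trimethylsilyl)octa-1,6-dien-3-one | Cc1ccc(O[Si](C)(C)C(C)(C)C)c(C)c1CC/C(=C\[Si](C)(C)C)C(=O)CC/C(C)=C/CO[Si](C(C)C)(C(C)C)C(C)C
F2 | step 10 | (S)-enantiomer of alcohol 14 (9S) | Cc1ccc(O[Si](C)(C)C(C)(C)C)c(C)c1CC/C(=C\[Si](C)(C)C)[C@@H](O)CC/C(C)=C/CO[Si](C(C)C)(C(C)C)C(C)C
F3 | step 10 | (9R)-allylic chloride with aryl silyl ether | Cc1ccc(O[Si](C)(C)C(C)(C)C)c(C)c1CC/C(=C\[Si](C)(C)C)[C@H](Cl)CC/C(C)=C/CO[Si](C(C)C)(C(C)C)C(C)C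
F4 | step 10 | (9R)-allylic chloride with free phenol | Cc1ccc(O)c(C)c1CC/C(=C\[Si](C)(C)C)[C@H](Cl)CC/C(C)=C/CO[Si](C(C)C)(C(C)C)C(C)C
F5 | step 13 | (13E)-15-(triisopropylsilyloxy)-19-norlabda-4,8(17),13-trien-3-one | C=C1CCC2=C(C)C(=O)CC[C@]2(C)[C@H]1CC/C(C)=C/CO[Si](C(C)C)(C(C)C)C(C)C
F6 | step 13 | trimethylsilyl enol ether (C3–C4) of the 5α-H ketone | C=C1CC[C@H]2C(C)=C(O[Si](C)(C)C)CC[C@]2(C)[C@H]1CC/C(C)=C/CO[Si](C(C)C)(C(C)C)C(C)C
F7 | step 18 | (13S,14S)-13,14-epoxylabd-8(17)-en-15-ol | C=C1CC[C@H]2C(C)(C)CCC[C@]2(C)[C@H]1CC[C@]3(C)O[C@H]3CO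
F8 | step 18 | (13S,14R)-14,15-epoxylabd-8(17)-en-13-ol | C=C1CC[C@H]2C(C)(C)CCC[C@]2(C)[C@H]1CC[C@](C)(O)[C@H]3CO3
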